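**Assumption:** (2S)-pinocembrin (2) is bought as the natural enantiomer. In the first benzylation of its 7-phenolate, C8 is assumed to react faster than C6, and any C6 regioisomer is removed by chromatography.

## Retrosynthetic overview
1. Target **1** ⇒ (2S)-pinocembrin **2** (bought, so the C2 stereocentre is already set and no ring is built) + the short-arm alcohol **3** at C8 and the long-arm alcohol **4** at C6. The two Ar–CH2–Ar bonds to the flavanone are made by photodehydrative C-benzylation, C8 first and C6 second.
2. Long arm **4** ⇒ **3** (as its o-quinone methide) + salicylaldehyde **6** (para C–H), then CHO → CH2OH.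
3. Short arm **3** ⇒ salicyl alcohol **5** (as its o-quinone methide) + salicylaldehyde **6** (para C–H), then CHO → CH2OH.
4. All five ArCH2Ar bonds come from one photochemical o-hydroxybenzyl alcohol dehydration that gives an o-quinone methide, followed by trapping at the most nucleophilic phenolate carbon. The only other operations are two NaBH4 reductions, run on arm fragments that contain no flavanone ketone.

## Route

**Step 1**
Reactants: **5** salicyl alcohol (2-hydroxybenzyl alcohol, 1 equiv); **6** salicylaldehyde (4 equiv)
Product: **7** 2-hydroxy-5-(2-hydroxybenzyl)benzaldehyde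
Conditions: hν (300 nm, Rayonet), 0.1 M aq. NaHCO3/MeCN 1:1 (pH ≈ 8.3), N2, 25 °C
Reagents that add atoms: none
Why: Proposed new method: the excited o-hydroxybenzyl alcohol undergoes ESIPT and loses water to give an o-quinone methide, which the salicylaldehyde phenolate (pKa ≈ 8.4, so it is the only ionised phenol at this pH) attacks by 1,4-addition through its para carbon. The closest known reactions are Wan-type photogeneration of o-quinone methides and thermal phenol–methylol (resol-type) condensation. The O-adduct is a photolabile 2-hydroxybenzyl aryl ether and reverts to the o-quinone methide, and water addition only regenerates **5**. The C–C adduct has no benzylic OH and is photostable, so the reaction funnels into **7**. No stereocentre is formed.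

**Step 2**
Reactants: **7**
Product: **3** 2-(hydroxymethyl)-4-[(2-hydroxyphenyl)methyl]phenol
Conditions: NaBH4 (2 equiv), MeOH, 0 °C → 25 °C, 1 h
Reagents that add atoms: none
Why: Aldehyde reduction by hydride; the free phenols are untouched and no stereocentre is involved.

**Step 3**
Reactants: **3** (1 equiv); **6** salicylaldehyde (4 equiv)
Product: **8** 2-hydroxy-5-{[2-hydroxy-5-(2-hydroxybenzyl)phenyl]methyl}benzaldehyde
Conditions: hν (300 nm), 0.1 M aq. NaHCO3/MeCN 1:1, N2, 25 °C
Reagents that add atoms: none
Why: Proposed new method: the same ESIPT photodehydration now takes place at the ortho-CH2OH of **3**, and the resulting o-quinone methide is trapped at C5 of the salicylaldehyde phenolate; this is the same chemistry as Step 1 with a larger electrophile. The product phenols (pKa ≈ 10) stay neutral and far less nucleophilic at pH 8.3. No stereocentre is formed.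

**Step 4**
Reactants: **8**
Product: **4** 2-(hydroxymethyl)-4-({2-hydroxy-5-[(2-hydroxyphenyl)methyl]phenyl}methyl)phenol
Conditions: NaBH4 (2 equiv), MeOH, 0 °C → 25 °C, 1 h
Reagents that add atoms: none
Why: Chemoselective aldehyde reduction. No flavanone is present, so there is no ketone to compete.

**Step 5**
Reactants: **2** (2S)-pinocembrin (1.3 equiv); **3** (1 equiv)
Product: **9** (2S)-8-{2-hydroxy-5-[(2-hydroxyphenyl)methyl]benzyl}-5,7-dihydroxyflavanone
Conditions: hν (300 nm), 0.1 M aq. NaHCO3/MeCN 1:1 (pH ≈ 8.3), N2, 25 °C; chromatography to remove the C6 isomer and bis-adduct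
Reagents that add atoms: none
Why: Proposed new method: the photogenerated o-quinone methide from **3** is intercepted by the 7-phenolate of **2** (pKa ≈ 7.3), which is a phloroglucinol-type C-nucleophile, at its more reactive C8. This is the same photodehydration as Steps 1 and 3, with a flavanone C–H as the trap, which has not been shown before. The C2 stereocentre is untouched; it is protected from retro-oxa-Michael ring opening by the mild pH, room temperature and the electron-rich 7-phenolate.

**Step 6**
Reactants: **9** (1 equiv); **4** (1.5 equiv)
Product: **1** Sarmentosumin D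
Conditions: hν (300 nm), 0.1 M aq. NaHCO3/MeCN 1:1, N2, 25 °C
Reagents that add atoms: none
Why: Proposed new method: the photo-o-quinone methide from **4** is trapped at C6, the only remaining nucleophilic carbon of the 7-phenolate of **9**, which again is a photodehydrative phenolate C-benzylation. The C2 (S) centre is carried through unchanged.

## Compound list
1 | Sarmentosumin D | O=C1C[C@@H](c2ccccc2)Oc2c(Cc3cc(Cc4ccccc4O)ccc3O)c(O)c(Cc3cc(Cc4cc(Cc5ccccc5O)ccc4O)ccc3O)c(O)c21 | target
2 | (2S)-pinocembrin, (S)-5,7-dihydroxyflavanone | O=C1C[C@@H](c2ccccc2)Oc2cc(O)cc(O)c21 | starting material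
3 | 2-(hydroxymethyl)-4-[(2-hydroxyphenyl)methyl]phenol | OCc1cc(Cc2ccccc2O)ccc1O | intermediate
4 | 2-(hydroxymethyl)-4-({2-hydroxy-5-[(2-hydroxyphenyl)methyl]phenyl}methyl)phenol | OCc1cc(Cc2cc(Cc3ccccc3O)ccc2O)ccc1O | intermediate
5 | salicyl alcohol (2-hydroxybenzyl alcohol) | OCc1ccccc1O | starting material
6 | salicylaldehyde | O=Cc1ccccc1O | starting material
7 | 2-hydroxy-5-(2-hydroxybenzyl)benzaldehyde | O=Cc1cc(Cc2ccccc2O)ccc1O | intermediate
8 | 2-hydroxy-5-{[2-hydroxy-5-(2-hydroxybenzyl)phenyl]methyl}benzaldehyde | O=Cc1cc(Cc2cc(Cc3ccccc3O)ccc2O)ccc1O | intermediate
9 | (2S)-8-{2-hydroxy-5-[(2-hydroxyphenyl)methyl]benzyl}-5,7-dihydroxyflavanone | O=C1C[C@@H](c2ccccc2)Oc2c(Cc3cc(Cc4ccccc4O)ccc3O)c(O)cc(O)c21 | intermediate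

## Totals
- Total steps: 6.
- Longest linear sequence: 5 (Steps 1 → 2 → 3 → 4 → 6).

## Three steps most likely to fail
1. **Step 5 (proposed new method).** Risks are C8 versus C6 selectivity, bis-alkylation, and UV-induced ring opening or racemisation of the flavanone.
   Fallback (known chemistry): convert **3** to its benzylic dimethylaminomethyl Mannich base or quaternary ammonium salt, then do a thermal o-quinone methide alkylation of **2** in aqueous NaHCO3 at about 60 °C. This replaces the photochemical step and avoids irradiating the flavanone.
2. **Step 3.** Over-alkylation and oligomerisation of the electron-rich arm phenols, o-quinone methide dimerisation, and the inner-filter effect of salicylaldehyde (the same risks apply to Step 1).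
   Fallback: build **4** by Suzuki–Miyaura coupling of 2-methoxybenzyl bromide with 3-formyl-4-methoxyphenylboronic acid. Repeat that coupling once more to extend the chain, then do BBr3 demethylation and NaBH4 reduction, which gives the same arm alcohol by cross-coupling.
3. **Step 6.** Steric hindrance at C6 next to the new C8 arm, and photodegradation of the polyphenolic product.
   Fallback: build the C6 arm stepwise on **9**. First benzylate C6 with salicyl alcohol **5**, then couple the para carbon of that new ring with the o-quinone methide of **3**. This avoids handling the large preformed arm **4**.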